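**Assumptions (one line each)**
- Enantiopure (S)-(+)-terpinen-4-ol is purchased; a lower-ee lot would be upgraded by preparative chiral SFC before use.
- Daucane numbering is used for the bicyclic compounds (C1 = ring-fusion carbon bearing CH3, C4 = carbinol bearing iPr, C5 = ring-fusion CH, C6 = ester carbon, C8=C9 = ring alkene/epoxide, C14 = carbon on C8); β means the face of the C1 methyl.
- Rh2(S-DOSP)4 is assigned as the matched catalyst from the empirical induction model for this catalyst family; this assignment is the least certain stereochemical point, and the R catalyst is substituted if the C1 epimer forms.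

**Retrosynthetic overview**
1. Target ⇐ dauc-8-ene-4β,6α-diol: 6α-OH-directed α-epoxidation of C8=C9, then selective C6 acylation and debenzylation.
2. Dauc-8-ene-4β,6α-diol ⇐ dauca-5,8-dien-4β-ol: 4β-OH-directed epoxidation of C5=C6, Ti(III) reductive opening (sets the trans ring fusion), oxidation, 4-OH-directed anti reduction (sets 6α-OH).
3. C8 methyl ⇐ C8 methyl ester (reduction/deoxygenation).
4. Seven-membered ring and C1 quaternary centre ⇐ Rh-vinylcarbenoid cyclopropanation/divinylcyclopropane Cope [4+3] of a 2-methyl-1-vinylcyclopentene with methyl 2-diazobut-3-enoate (the new step).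
5. Five-membered ring (formed first) ⇐ (S)-terpinen-4-ol by ozonolysis, intramolecular aldol condensation and Wittig methylenation; the C4 carbinol comes from the chiral pool.

**Route**

Step 1
Reactants: 1, (S)-(+)-terpinen-4-ol
Product: 2, (S)-triethyl[(1-isopropyl-4-methylcyclohex-3-en-1-yl)oxy]silane
Conditions: TESOTf, 2,6-lutidine, CH2Cl2, −78 → 0 °C
Reagents that add atoms: triethylsilyl triflate, CC[Si](CC)(CC)OS(=O)(=O)C(F)(F)F
Why: Silyl triflate silylation of the tertiary alcohol masks the OH (needed later to avoid O–H insertion and β-elimination) without touching the stereocentre.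

Step 2
Reactants: 2
Product: 3, (S)-3-isopropyl-6-oxo-3-(triethylsilyloxy)heptanal
Conditions: O3, CH2Cl2, −78 °C; then PPh3, −78 °C → rt
Reagents that add atoms: ozone, [O-][O+]=O
Why: Ozonolysis with reductive work-up cleaves the only C=C into the methyl ketone and the aldehyde; the carbinol stereocentre is not involved.

Step 3
Reactants: 3
Product: 4, (R)-5-isopropyl-2-methyl-5-(triethylsilyloxy)cyclopent-1-ene-1-carbaldehyde
Conditions: Bn2NH·TFA (0.3 equiv), benzene, 50 °C
Reagents that add atoms: none
Why: Amine-salt-mediated intramolecular aldol condensation, in which the aldehyde enamine attacks the methyl ketone (5-ring closure) and the new free tertiary aldol OH dehydrates in preference to the hindered OTES group, giving the tetrasubstituted enal.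

Step 4
Reactants: 4
Product: 5, (R)-triethyl[(1-isopropyl-3-methyl-2-vinylcyclopent-2-en-1-yl)oxy]silane
Conditions: Ph3PCH3Br, KHMDS, THF, −78 → 0 °C
Reagents that add atoms: methyltriphenylphosphonium bromide, C[P+](c1ccccc1)(c1ccccc1)c1ccccc1.[Br-]
Why: Wittig methylenation of the non-enolisable enal gives the 1-vinylcyclopentene diene under basic conditions that the allylic silyl ether tolerates.

Step 5
Reactants: 6, methyl but-3-enoate
Product: 7, methyl 2-diazobut-3-enoate
Conditions: p-ABSA, DBU, MeCN, 0 °C; used cold and immediately
Reagents that add atoms: 4-acetamidobenzenesulfonyl azide, CC(=O)Nc1ccc(cc1)S(=O)(=O)N=[N+]=[N-]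
Why: Regitz diazo transfer to the doubly activated (ester and vinyl) CH2 gives the donor/acceptor vinyldiazoacetate.

Step 6
Reactants: 5; 7 (2–3 equiv, slow addition)
Product: 8, methyl 4β-(triethylsilyloxy)dauca-5,8-dien-14-oate [methyl (3R,8aR)-3-isopropyl-8a-methyl-3-(triethylsilyloxy)-1,2,3,5,8,8a-hexahydroazulene-6-carboxylate]
Conditions: Rh2(S-DOSP)4 (1 mol %), pentane, −40 °C → rt; then toluene, 100 °C
Reagents that add atoms: none (all product atoms come from 5 and 7; N2 is lost)
Why: Proposed new method: tandem Rh-vinylcarbenoid cyclopropanation/divinylcyclopropane rearrangement has not been shown on a 2-methyl-1-vinylcyclopentene bearing a fully substituted allylic carbinol, nor used to build a 5–7 ring-fusion quaternary centre under combined substrate/catalyst control; the carbenoid should cyclopropanate only the monosubstituted vinyl group (the tetrasubstituted ring alkene is inert), placing its own vinyl group cis to the cyclopentenyl group on the face chosen by the catalyst, a face that my analysis suggests is also weakly favoured by the substrate (approach anti to the C4 isopropyl group in the s-trans diene), and the cis-divinylcyclopropane should then undergo a boat Cope rearrangement (heating needed because C1 is fully substituted with an inward methyl) that forms C1–C10 on the opposite ring face, giving C10 α and CH3 β with C8=C9 and C5=C6 in place; the closest known reaction type is the Davies asymmetric cyclopropanation/Cope formal [4+3] of vinyldiazoacetates with dienes.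

Step 7
Reactants: 8
Product: 9, 4β-(triethylsilyloxy)dauca-5,8-dien-14-ol
Conditions: DIBAL-H, CH2Cl2, −78 °C
Reagents that add atoms: none
Why: DIBAL 1,2-reduction of the conjugated ester gives the primary allylic alcohol without touching the silyl ether or the alkenes.

Step 8
Reactants: 9
Product: 10, 4β-(triethylsilyloxy)dauca-5,8-diene
Conditions: MsCl, Et3N, CH2Cl2, −30 °C; then LiEt3BH, THF, −30 → 0 °C
Reagents that add atoms: none
Why: Sulfonate activation and Super-Hydride SN2 displacement at the unhindered primary allylic carbon converts CH2OH into the C8 methyl with the alkene kept at C8=C9.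

Step 9
Reactants: 10
Product: 11, dauca-5,8-dien-4β-ol
Conditions: TBAF, THF, 0 °C → rt
Reagents that add atoms: none
Why: Fluoride desilylation frees the tertiary allylic alcohol under non-acidic conditions, avoiding ionisation or elimination.

Step 10
Reactants: 11
Product: 12, 5β,6β-epoxydauc-8-en-4β-ol
Conditions: VO(acac)2 (5 mol %), t-BuOOH, 2,6-lutidine, CH2Cl2, 0 °C
Reagents that add atoms: tert-butyl hydroperoxide, CC(C)(C)OO
Why: Vanadium-catalysed hydroxyl-directed epoxidation reacts only at the allylic C5=C6 alkene (C8=C9 is remote and untouched) and delivers oxygen syn to the 4β-OH, giving the β-epoxide.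

Step 11
Reactants: 12
Product: 13, dauc-8-ene-4β,6β-diol with 5α-H
Conditions: Cp2TiCl2, Zn, 1,4-cyclohexadiene, THF, rt
Reagents that add atoms: none
Why: Ti(III) (Nugent–RajanBabu) reductive epoxide opening cleaves C5–O to the tertiary C5 radical, which takes H from cyclohexadiene on the α-face, anti to the adjacent β-titanoxy group, the β C1-methyl and the β C4–O, so H5 is α (trans ring fusion) and C6–O stays β.

Step 12
Reactants: 13
Product: 14, 4β-hydroxydauc-8-en-6-one (5α-H)
Conditions: Dess–Martin periodinane, NaHCO3, CH2Cl2, 0 °C
Reagents that add atoms: none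
Why: Buffered Dess–Martin oxidation converts only the secondary C6 alcohol (the tertiary C4-OH is inert) under conditions mild enough to avoid C5 epimerisation, retro-aldol cleavage or alkene migration.

Step 13
Reactants: 14
Product: 15, dauc-8-ene-4β,6α-diol
Conditions: Me4NBH(OAc)3, MeCN–AcOH, −30 °C
Reagents that add atoms: none
Why: Evans–Saksena hydroxyl-directed reduction delivers hydride intramolecularly from the boron bound to the 4β-oxygen onto the β-face of the C6 ketone, giving the anti-1,3-diol with 6α-OH (undirected hydride would attack the α-face and give the wrong epimer).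

Step 14
Reactants: 15
Product: 16, 8α,9α-epoxydaucane-4β,6α-diol
Conditions: VO(acac)2 (5 mol %), t-BuOOH, 2,6-lutidine, CH2Cl2, 0 °C → rt
Reagents that add atoms: tert-butyl hydroperoxide, CC(C)(C)OO
Why: Vanadium-catalysed epoxidation directed by the homoallylic 6α-OH delivers oxygen to the α-face of C8=C9, which is also the face away from the axial C1 methyl; the base buffer suppresses transannular opening by the 4-OH.

Step 15
Reactants: 16; 17, 4-(benzyloxy)benzoyl chloride
Product: 18, 8α,9α-epoxy-4β-hydroxydaucan-6α-yl 4-(benzyloxy)benzoate
Conditions: 17, Et3N, DMAP, CH2Cl2, 0 °C → rt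
Reagents that add atoms: none beyond reactant 17
Why: DMAP-catalysed acylation occurs only at the secondary equatorial 6α-OH because the tertiary 4-OH is unreactive; no stereocentre is touched.

Step 16
Reactants: 18
Product: 19, target
Conditions: H2 (1 atm), 10% Pd/C, EtOAc, rt
Reagents that add atoms: none
Why: Neutral hydrogenolysis removes the aryl benzyl ether; the aliphatic trisubstituted epoxide, the non-benzylic ester and the tertiary alcohol are stable, and no alkene remains.

**Compound list**
1 | (S)-(+)-terpinen-4-ol [(S)-1-isopropyl-4-methylcyclohex-3-en-1-ol] | CC(C)[C@]1(O)CCC(C)=CC1 | starting material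
2 | (S)-triethyl[(1-isopropyl-4-methylcyclohex-3-en-1-yl)oxy]silane | CC(C)[C@]1(O[Si](CC)(CC)CC)CCC(C)=CC1 | intermediate
3 | (S)-3-isopropyl-6-oxo-3-(triethylsilyloxy)heptanal | CC(C)[C@](CC=O)(O[Si](CC)(CC)CC)CCC(C)=O | intermediate
4 | (R)-5-isopropyl-2-methyl-5-(triethylsilyloxy)cyclopent-1-ene-1-carbaldehyde | CC(C)[C@]1(O[Si](CC)(CC)CC)CCC(C)=C1C=O | intermediate
5 | (R)-triethyl[(1-isopropyl-3-methyl-2-vinylcyclopent-2-en-1-yl)oxy]silane | CC(C)[C@]1(O[Si](CC)(CC)CC)CCC(C)=C1C=C | intermediate
6 | methyl but-3-enoate | C=CCC(=O)OC | starting material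
7 | methyl 2-diazobut-3-enoate | C=CC(=[N+]=[N-])C(=O)OC | intermediate
8 | methyl 4β-(triethylsilyloxy)dauca-5,8-dien-14-oate [methyl (3R,8aR)-3-isopropyl-8a-methyl-3-(triethylsilyloxy)-1,2,3,5,8,8a-hexahydroazulene-6-carboxylate] | CC(C)[C@]1(O[Si](CC)(CC)CC)CC[C@]2(C)CC=C(C(=O)OC)CC=C21 | intermediate
9 | 4β-(triethylsilyloxy)dauca-5,8-dien-14-ol | CC(C)[C@]1(O[Si](CC)(CC)CC)CC[C@]2(C)CC=C(CO)CC=C21 | intermediate
10 | 4β-(triethylsilyloxy)dauca-5,8-diene | CC(C)[C@]1(O[Si](CC)(CC)CC)CC[C@]2(C)CC=C(C)CC=C21 | intermediate
11 | dauca-5,8-dien-4β-ol | CC(C)[C@]1(O)CC[C@]2(C)CC=C(C)CC=C21 | intermediate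
12 | 5β,6β-epoxydauc-8-en-4β-ol | CC(C)[C@]1(O)CC[C@]2(C)CC=C(C)C[C@H]3O[C@]321 | intermediate
13 | dauc-8-ene-4β,6β-diol, 5α-H | CC(C)[C@]1(O)CC[C@]2(C)CC=C(C)C[C@@H](O)[C@H]21 | intermediate
14 | 4β-hydroxydauc-8-en-6-one, 5α-H | CC(C)[C@]1(O)CC[C@]2(C)CC=C(C)CC(=O)[C@H]21 | intermediate
15 | dauc-8-ene-4β,6α-diol | CC(C)[C@]1(O)CC[C@]2(C)CC=C(C)C[C@H](O)[C@H]21 | intermediate
16 | 8α,9α-epoxydaucane-4β,6α-diol | CC(C)[C@]1(O)CC[C@]2(C)C[C@@H]3O[C@]3(C)C[C@H](O)[C@H]21 | intermediate
17 | 4-(benzyloxy)benzoyl chloride | O=C(Cl)c1ccc(OCc2ccccc2)cc1 | starting material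
18 | 8α,9α-epoxy-4β-hydroxydaucan-6α-yl 4-(benzyloxy)benzoate | CC(C)[C@]1(O)CC[C@]2(C)C[C@@H]3O[C@]3(C)C[C@H](OC(=O)c3ccc(OCc4ccccc4)cc3)[C@H]21 | intermediate
19 | 8α,9α-epoxy-4β-hydroxydaucan-6α-yl 4-hydroxybenzoate | CC(C)[C@]1(O)CC[C@]2(C)C[C@@H]3O[C@]3(C)C[C@H](OC(=O)c3ccc(O)cc3)[C@H]21 | target

**Totals**
- Total step count: 16.
- Longest linear sequence: 15 steps (1 → 19 through steps 1–4 and 6–16; step 5 is a one-step side branch).

**Three steps most likely to fail, with fallbacks**
1. Step 6 (proposed new [4+3]). Risks are a slow Cope rearrangement at the fully substituted C1 terminus (competing homodienyl H-shift), modest facial selectivity, and a wrong catalyst-enantiomer assignment. Fallback (known chemistry, no carbenoid): build the divinylcyclopropane stepwise from enal 4 by Horner–Wadsworth–Emmons olefination to the dienoate, Corey–Chaykovsky cyclopropanation of the α,β-alkene, and ester-enolate aldol with acetaldehyde followed by dehydration to install the vinyl group; then thermal divinylcyclopropane rearrangement to 8 with chromatographic separation of C1 epimers.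
2. Step 3 (aldol condensation). The β-silyloxy aldehyde may lose the C4 oxygen by E1cB or undergo retro-aldol instead of cyclising. Fallback: make diene 5 without a C6 carbonyl. Sharpless epoxidation of 2-isopropylprop-2-en-1-ol, methallyl-cuprate opening of the epoxide, oxidation and Ohira–Bestmann alkynylation give the tertiary propargylic carbinol, which is silylated and closed by ring-closing enyne metathesis (Grubbs II, ethylene) to 5.
3. Step 11 (Ti(III) opening). The hindered tertiary radical may be deoxygenated back to 11 or take hydrogen on the wrong face. Fallback: drop the epoxide sequence and hydroborate ester 8 (BH3·THF, then H2O2/NaOH). The ester deactivates C8=C9, and the β-face of C5=C6 carries the OTES group and the angular methyl, so α-addition would install H5α and 6α-OH directly; DIBAL, selective allylic deoxygenation and TBAF then give 15. The α-face selectivity here is uncertain because the C4 isopropyl group sits on that face, which is why it is the fallback and not the main route.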